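**Retrosynthetic overview**
1. C11–C12: late Stille union of the C1–C11 vinyl iodide acid 24 with the C12–C24 dienyl-lactone vinylstannane 37; only C8 oxidation and desilylation follow.
2. 37: C17–C18 Stille union of lactone stannane 35 with (Z)-vinyl iodide 28, then hydrostannation of the terminal alkyne.
3. 24: C8–C9 by chiral allenylzinc addition (sets C9), C6–C7 by anti-crotylboration, C3–C4 by organocopper addition to ethyl but-2-ynoate.
4. Ring order: the only ring, dihydropyranone ring A, is closed first (anti-crotylboration, acryloylation, ring-closing metathesis) and carried through both couplings.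
5. C5 and C15 both come from (S)-3-bromo-2-methylpropan-1-ol.

Assumption: the SMILES is read literally, i.e. (2E,5R,6R,7R,9S,10E,12E,15R,16Z,18E) with a trans (2R,3S) lactone and an anti,anti C5–C7 triad. Chain numbering is C1 = CO2H to C19 (attached to the ring); ring carbons are C20–C24.

**East fragment, main line**

Step 1
Reactants: 1 (S)-3-bromo-2-methylpropan-1-ol
Product: 2 (S)-(3-bromo-2-methylpropoxy)(tert-butyl)dimethylsilane
Conditions: TBSCl, imidazole, CH2Cl2, 0 °C → rt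
Reagents that add atoms: tert-butyldimethylsilyl chloride, CC(C)(C)[Si](C)(C)Cl
Why: Silyl ether formation (substitution at silicon) masks the hydroxyl for the organometallic steps and leaves the stereocentre untouched; 2 also feeds step 16.

Step 2
Reactants: 2 (S)-(3-bromo-2-methylpropoxy)(tert-butyl)dimethylsilane; 3 ethyl but-2-ynoate
Product: 6 ethyl (2E,5R)-6-[(tert-butyldimethylsilyl)oxy]-3,5-dimethylhex-2-enoate, via Grignard reagent 4 (not isolated), via organocopper reagent 5 (not isolated)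
Conditions: Mg, THF, 40 °C; CuBr·SMe2, THF, −45 °C; then 3, −78 °C; aq. NH4Cl at −78 °C
Reagents that add atoms: none
Why: Syn carbocupration (conjugate addition) of the alkylcopper to the ynoate at −78 °C, then protonation with retention, gives the (E)-trisubstituted enoate.

Step 3
Reactants: 6 ethyl (2E,5R)-6-[(tert-butyldimethylsilyl)oxy]-3,5-dimethylhex-2-enoate
Product: 7 ethyl (2E,5R)-6-hydroxy-3,5-dimethylhex-2-enoate
Conditions: camphorsulfonic acid (10 mol %), EtOH, rt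
Reagents that add atoms: none
Why: Acid-catalysed ethanolysis of the primary silyl ether; ethanol avoids ester scrambling and acid avoids oxa-Michael closure.

Step 4
Reactants: 7 ethyl (2E,5R)-6-hydroxy-3,5-dimethylhex-2-enoate
Product: 8 ethyl (2E,5R)-3,5-dimethyl-6-oxohex-2-enoate
Conditions: Dess–Martin periodinane, NaHCO3, CH2Cl2, 0 °C → rt; used crude
Reagents that add atoms: none
Why: Buffered Dess–Martin oxidation gives the α-methyl aldehyde without epimerisation.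

Step 5
Reactants: 8 ethyl (2E,5R)-3,5-dimethyl-6-oxohex-2-enoate
Product: 10 ethyl (2E,5R,6R,7S)-6-hydroxy-3,5,7-trimethylnona-2,8-dienoate, via borinate 9 (not isolated)
Conditions: trans-but-2-ene, n-BuLi, KOt-Bu, THF, −78 → −45 °C; (−)-Ipc2BOMe, −78 °C; BF3·OEt2; then 8, −78 °C; NaOH, H2O2, 0 °C → rt
Reagents that add atoms: trans-but-2-ene, C/C=C/C
Why: Brown crotylboration through a chair transition state: the (E)-crotyl geometry gives the 6,7-anti relation, and the (−)-Ipc2B group (from (+)-α-pinene) directs attack to the Si face, overriding the weak Felkin bias to give the 5,6-anti triad.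

Step 6
Reactants: 10 ethyl (2E,5R,6R,7S)-6-hydroxy-3,5,7-trimethylnona-2,8-dienoate
Product: 11 ethyl (2E,5R,6R,7S)-6-[(tert-butyldimethylsilyl)oxy]-3,5,7-trimethylnona-2,8-dienoate
Conditions: TBSOTf, 2,6-lutidine, CH2Cl2, −78 → 0 °C
Reagents that add atoms: tert-butyldimethylsilyl trifluoromethanesulfonate, CC(C)(C)[Si](C)(C)OS(=O)(=O)C(F)(F)F
Why: Silylation of the hindered secondary alcohol with the silyl triflate protects C6–OH until the last step.

Step 7
Reactants: 11 ethyl (2E,5R,6R,7S)-6-[(tert-butyldimethylsilyl)oxy]-3,5,7-trimethylnona-2,8-dienoate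
Product: 13 ethyl (2E,5R,6R,7R)-6-[(tert-butyldimethylsilyl)oxy]-3,5,7-trimethyl-8-oxooct-2-enoate, via diol 12 (not isolated)
Conditions: OsO4 (2 mol %), NaIO4, 2,6-lutidine, 1,4-dioxane/H2O (3:1), rt
Reagents that add atoms: osmium tetroxide, O=[Os](=O)(=O)=O; sodium periodate, [Na+].[O-]I(=O)(=O)=O
Why: Lemieux–Johnson cleavage; the terminal vinyl group is dihydroxylated much faster than the electron-poor trisubstituted enoate, and the lutidine buffer keeps C7 intact.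

**Chiral propargylic mesylate**

Step 8
Reactants: 14 methyl 2-hydroxyacetate (methyl glycolate)
Product: 15 methyl 2-[(tert-butyldimethylsilyl)oxy]acetate
Conditions: TBSCl, imidazole, DMF, rt
Reagents that add atoms: tert-butyldimethylsilyl chloride, CC(C)(C)[Si](C)(C)Cl
Why: Silyl ether formation installs the group that later protects the C9 hydroxymethyl.

Step 9
Reactants: 15 methyl 2-[(tert-butyldimethylsilyl)oxy]acetate
Product: 16 2-[(tert-butyldimethylsilyl)oxy]-N-methoxy-N-methylacetamide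
Conditions: MeNHOMe·HCl, i-PrMgCl, THF, −20 °C; aq. NH4Cl
Reagents that add atoms: N,O-dimethylhydroxylamine hydrochloride, CNOC.Cl
Why: Weinreb amide formation by aminolysis of the ester with the magnesium amide.

Step 10
Reactants: 16 2-[(tert-butyldimethylsilyl)oxy]-N-methoxy-N-methylacetamide
Product: 17 1-[(tert-butyldimethylsilyl)oxy]pent-3-yn-2-one
Conditions: CH3C≡CMgBr, THF, −78 → 0 °C; aq. NH4Cl
Reagents that add atoms: prop-1-yn-1-ylmagnesium bromide, CC#C[Mg]Br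
Why: Weinreb ketone synthesis; the chelated tetrahedral adduct prevents over-addition.

Step 11
Reactants: 17 1-[(tert-butyldimethylsilyl)oxy]pent-3-yn-2-one
Product: 18 (2R)-1-[(tert-butyldimethylsilyl)oxy]pent-3-yn-2-ol
Conditions: RuCl[(S,S)-TsDPEN](p-cymene) (1 mol %), KOH (1 mol %), i-PrOH, rt
Reagents that add atoms: none
Why: Noyori asymmetric transfer hydrogenation of an ynone; the alkyne takes the place of the aryl group in the usual model, so the (S,S)-catalyst delivers hydride to the face giving the (R)-carbinol (R because CH2OSi outranks the alkyne).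

Step 12
Reactants: 18 (2R)-1-[(tert-butyldimethylsilyl)oxy]pent-3-yn-2-ol
Product: 19 (2R)-1-[(tert-butyldimethylsilyl)oxy]pent-3-yn-2-yl methanesulfonate
Conditions: MsCl, Et3N, CH2Cl2, −78 °C; used crude
Reagents that add atoms: methanesulfonyl chloride, CS(=O)(=O)Cl
Why: Sulfonylation at oxygen with retention activates the propargylic position.

**East fragment, completion**

Step 13
Reactants: 13 ethyl (2E,5R,6R,7R)-6-[(tert-butyldimethylsilyl)oxy]-3,5,7-trimethyl-8-oxooct-2-enoate; 19 (2R)-1-[(tert-butyldimethylsilyl)oxy]pent-3-yn-2-yl methanesulfonate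
Product: 21 ethyl (2E,5R,6R,7S,8R,9S)-6-[(tert-butyldimethylsilyl)oxy]-9-{[(tert-butyldimethylsilyl)oxy]methyl}-8-hydroxy-3,5,7-trimethyldodec-2-en-10-ynoate, via allenylzinc 20 (not isolated)
Conditions: Pd(OAc)2 (5 mol %), PPh3 (5 mol %), Et2Zn (3 equiv), THF, −78 → −20 °C; aq. NH4Cl
Reagents that add atoms: none
Why: Marshall propargylation: zerovalent palladium opens the (R)-mesylate by anti SN2′, transmetallation gives allenylzinc 20, and its cyclic SE2′ addition joins C8 with net inversion at the propargylic carbon, setting C9 (S) and the 8,9-anti (Felkin) alcohol, whose C8 is oxidised later.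

Step 14
Reactants: 21 ethyl (2E,5R,6R,7S,8R,9S)-6-[(tert-butyldimethylsilyl)oxy]-9-{[(tert-butyldimethylsilyl)oxy]methyl}-8-hydroxy-3,5,7-trimethyldodec-2-en-10-ynoate
Product: 23 ethyl (2E,5R,6R,7S,8R,9S,10E)-6-[(tert-butyldimethylsilyl)oxy]-9-{[(tert-butyldimethylsilyl)oxy]methyl}-8-hydroxy-11-iodo-3,5,7-trimethyldodeca-2,10-dienoate, via vinylstannane 22 (not isolated)
Conditions: Bu3SnH, PdCl2(PPh3)2 (3 mol %), THF, 0 °C → rt; then I2, CH2Cl2, 0 °C
Reagents that add atoms: iodine, II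
Why: Palladium-catalysed syn hydrostannation puts tin on the less hindered, methyl-bearing alkyne carbon, and iododestannylation with retention gives the (E)-2-iodoalkene.

Step 15
Reactants: 23 ethyl (2E,5R,6R,7S,8R,9S,10E)-6-[(tert-butyldimethylsilyl)oxy]-9-{[(tert-butyldimethylsilyl)oxy]methyl}-8-hydroxy-11-iodo-3,5,7-trimethyldodeca-2,10-dienoate
Product: 24 (2E,5R,6R,7S,8R,9S,10E)-6-[(tert-butyldimethylsilyl)oxy]-9-{[(tert-butyldimethylsilyl)oxy]methyl}-8-hydroxy-11-iodo-3,5,7-trimethyldodeca-2,10-dienoic acid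
Conditions: LiOH·H2O, THF/MeOH/H2O (3:1:1), 40 °C; then 1 M HCl to pH 3
Reagents that add atoms: lithium hydroxide, [Li+].[OH-]
Why: Saponification frees the C1 acid while no base-sensitive ketone or lactone is present; silyl ethers and the vinyl iodide are stable to hydroxide.

**Middle fragment (C12–C17)**

Step 16
Reactants: 2 (S)-(3-bromo-2-methylpropoxy)(tert-butyl)dimethylsilane
Product: 25 tert-butyldimethyl{[(2R)-2-methylpent-4-yn-1-yl]oxy}silane
Conditions: LiC≡CH·H2NCH2CH2NH2, DMSO, 10 °C → rt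
Reagents that add atoms: lithium acetylide–ethylenediamine complex, [Li]C#C.NCCN
Why: SN2 alkylation of acetylide by the primary bromide; the descriptor changes to R only through priorities.

Step 17
Reactants: 25 tert-butyldimethyl{[(2R)-2-methylpent-4-yn-1-yl]oxy}silane
Product: 26 (2R)-2-methylpent-4-yn-1-ol
Conditions: Bu4NF, THF, 0 °C → rt
Reagents that add atoms: none
Why: Fluoride-induced desilylation of the primary silyl ether.

Step 18
Reactants: 26 (2R)-2-methylpent-4-yn-1-ol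
Product: 27 (2R)-2-methylpent-4-ynal
Conditions: Dess–Martin periodinane, NaHCO3, CH2Cl2, 0 °C; filtered solution used at once
Reagents that add atoms: none
Why: Buffered Dess–Martin oxidation; the volatile, epimerisable aldehyde is not concentrated.

Step 19
Reactants: 27 (2R)-2-methylpent-4-ynal
Product: 28 (4R,5Z)-6-iodo-4-methyloct-5-en-1-yne
Conditions: [n-PrPPh3]Br, n-BuLi, THF, 0 °C; I2, −78 °C; NaN(SiMe3)2, −78 → −20 °C; then 27, −78 °C → rt
Reagents that add atoms: propyltriphenylphosphonium bromide, CCC[P+](c1ccccc1)(c1ccccc1)c1ccccc1.[Br-]; iodine, II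
Why: Stork–Zhao-type Wittig olefination with the α-iodo ylide Ph3P=C(I)Et gives the (Z)-iodoalkene (iodine cis to the chain) under kinetic control.

**Lactone fragment (ring A)**

Step 20
Reactants: 29 prop-2-yn-1-ol
Product: 30 (2E)-3-(tributylstannyl)prop-2-en-1-ol
Conditions: Bu3SnH, AIBN (cat.), neat, 80 °C; chromatography
Reagents that add atoms: tributyltin hydride, CCCC[SnH](CCCC)CCCC
Why: Radical hydrostannation under equilibrating conditions gives mainly the (E)-β-stannyl allylic alcohol.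

Step 21
Reactants: 30 (2E)-3-(tributylstannyl)prop-2-en-1-ol
Product: 31 (2E)-3-(tributylstannyl)prop-2-enal
Conditions: MnO2, CH2Cl2, rt
Reagents that add atoms: none
Why: Allylic oxidation with MnO2 is neutral and leaves the vinylstannane intact.

Step 22
Reactants: 31 (2E)-3-(tributylstannyl)prop-2-enal
Product: 33 (1E,3S,4S)-4-methyl-1-(tributylstannyl)hexa-1,5-dien-3-ol, via borinate 32 (not isolated)
Conditions: trans-but-2-ene, n-BuLi, KOt-Bu, THF, −78 → −45 °C; (−)-Ipc2BOMe, −78 °C; BF3·OEt2; then 31, −78 °C; NaOH, H2O2, 0 °C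
Reagents that add atoms: trans-but-2-ene, C/C=C/C
Why: Brown (E)-crotylboration: the chair transition state gives the anti alcohol and the (−)-Ipc2B group directs Si-face attack, setting both ring stereocentres (C20, C21).

Step 23
Reactants: 33 (1E,3S,4S)-4-methyl-1-(tributylstannyl)hexa-1,5-dien-3-ol
Product: 34 (1E,3S,4S)-4-methyl-1-(tributylstannyl)hexa-1,5-dien-3-yl prop-2-enoate
Conditions: acryloyl chloride, i-Pr2NEt, DMAP (cat.), CH2Cl2, −20 → 0 °C
Reagents that add atoms: acryloyl chloride, C=CC(=O)Cl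
Why: O-acylation supplies the remaining three ring atoms; no stereocentre is touched.

Step 24
Reactants: 34 (1E,3S,4S)-4-methyl-1-(tributylstannyl)hexa-1,5-dien-3-yl prop-2-enoate
Product: 35 (5S,6S)-5-methyl-6-[(E)-2-(tributylstannyl)ethenyl]-5,6-dihydro-2H-pyran-2-one
Conditions: second-generation Grubbs catalyst RuCl2(=CHPh)(PCy3)(H2IMes) (5 mol %), CH2Cl2 (5 mM), 40 °C
Reagents that add atoms: none
Why: Ring-closing metathesis: the carbene loads on the terminal vinyl group and closes ring A onto the acrylate, giving the trans-5,6-disubstituted lactone from the anti alcohol; the 1,2-disubstituted vinylstannane is expected to be a spectator.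

**West fragment**

Step 25
Reactants: 35 (5S,6S)-5-methyl-6-[(E)-2-(tributylstannyl)ethenyl]-5,6-dihydro-2H-pyran-2-one; 28 (4R,5Z)-6-iodo-4-methyloct-5-en-1-yne
Product: 36 (5S,6R)-6-[(1E,3Z,5R)-3-ethyl-5-methylocta-1,3-dien-7-yn-1-yl]-5-methyl-5,6-dihydro-2H-pyran-2-one
Conditions: Pd2(dba)3 (5 mol %), AsPh3 (40 mol %), NMP, rt → 45 °C
Reagents that add atoms: none
Why: Stille coupling without copper or base joins C17–C18 with retention of both alkene geometries (18E, 16Z) and spares the terminal alkyne and lactone.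

Step 26
Reactants: 36 (5S,6R)-6-[(1E,3Z,5R)-3-ethyl-5-methylocta-1,3-dien-7-yn-1-yl]-5-methyl-5,6-dihydro-2H-pyran-2-one
Product: 37 (5S,6R)-6-[(1E,3Z,5R,7E)-3-ethyl-5-methyl-8-(tributylstannyl)octa-1,3,7-trien-1-yl]-5-methyl-5,6-dihydro-2H-pyran-2-one
Conditions: Bu3SnH (slow addition), Pd2(dba)3 (1 mol %), Cy3P·HBF4 (4 mol %), i-Pr2NEt (8 mol %), CH2Cl2, 0 °C
Reagents that add atoms: tributyltin hydride, CCCC[SnH](CCCC)CCCC
Why: Palladium-catalysed syn hydrostannation with the bulky phosphine gives the terminal (E)-vinylstannane; the terminal alkyne reacts far faster than the diene or the lactone.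

**Fragment union and endgame**

Step 27
Reactants: 24 (2E,5R,6R,7S,8R,9S,10E)-6-[(tert-butyldimethylsilyl)oxy]-9-{[(tert-butyldimethylsilyl)oxy]methyl}-8-hydroxy-11-iodo-3,5,7-trimethyldodeca-2,10-dienoic acid; 37 (5S,6R)-6-[(1E,3Z,5R,7E)-3-ethyl-5-methyl-8-(tributylstannyl)octa-1,3,7-trien-1-yl]-5-methyl-5,6-dihydro-2H-pyran-2-one
Product: 38 (2E,5R,6R,7S,8R,9S,10E,12E,15R,16Z,18E)-6-[(tert-butyldimethylsilyl)oxy]-9-{[(tert-butyldimethylsilyl)oxy]methyl}-17-ethyl-8-hydroxy-3,5,7,11,15-pentamethyl-19-[(2R,3S)-3-methyl-6-oxo-3,6-dihydro-2H-pyran-2-yl]nonadeca-2,10,12,16,18-pentaenoic acid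
Conditions: Pd(PPh3)4 (10 mol %), Cu(O2CC4H3S) (copper thiophene-2-carboxylate, 1.5 equiv), [NBu4][Ph2PO2] (2.5 equiv), DMF, rt
Reagents that add atoms: none
Why: Stille coupling promoted by the monovalent copper carboxylate, with phosphinate as tin scavenger, joins the two halves at C11–C12 at room temperature with retention of both geometries and without base, so the acid, free alcohol and lactone survive.

Step 28
Reactants: 38 (the C8 alcohol from step 27)
Product: 39 (2E,5R,6R,7R,9S,10E,12E,15R,16Z,18E)-6-[(tert-butyldimethylsilyl)oxy]-9-{[(tert-butyldimethylsilyl)oxy]methyl}-17-ethyl-3,5,7,11,15-pentamethyl-19-[(2R,3S)-3-methyl-6-oxo-3,6-dihydro-2H-pyran-2-yl]-8-oxononadeca-2,10,12,16,18-pentaenoic acid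
Conditions: Dess–Martin periodinane, NaHCO3, CH2Cl2, 0 °C
Reagents that add atoms: none
Why: Buffered Dess–Martin oxidation of the only free alcohol gives the C8 ketone without epimerising C7 or C9.

Step 29
Reactants: 39 (the bis-silyl keto acid from step 28)
Product: 40 (2E,5R,6R,7R,9S,10E,12E,15R,16Z,18E)-17-ethyl-6-hydroxy-9-(hydroxymethyl)-3,5,7,11,15-pentamethyl-19-[(2R,3S)-3-methyl-6-oxo-3,6-dihydro-2H-pyran-2-yl]-8-oxononadeca-2,10,12,16,18-pentaenoic acid
Conditions: HF·pyridine, pyridine, THF, 0 °C → rt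
Reagents that add atoms: none
Why: Buffered acidic fluoride desilylation removes both silyl ethers without the retro-aldol, elimination or lactone opening that basic fluoride would risk.

**Compound list**

1 | (S)-3-bromo-2-methylpropan-1-ol | OC[C@H](C)CBr | starting material
2 | (S)-(3-bromo-2-methylpropoxy)(tert-butyl)dimethylsilane | CC(C)(C)[Si](C)(C)OC[C@H](C)CBr | intermediate
3 | ethyl but-2-ynoate | CCOC(=O)C#CC | starting material
4 | {(2S)-3-[(tert-butyldimethylsilyl)oxy]-2-methylpropyl}magnesium bromide | CC(C)(C)[Si](C)(C)OC[C@H](C)C[Mg]Br | intermediate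
5 | {(2S)-3-[(tert-butyldimethylsilyl)oxy]-2-methylpropyl}copper, RCu·MgBr2 | CC(C)(C)[Si](C)(C)OC[C@H](C)C[Cu] | intermediate
6 | ethyl (2E,5R)-6-[(tert-butyldimethylsilyl)oxy]-3,5-dimethylhex-2-enoate | CC(C)(C)[Si](C)(C)OC[C@H](C)C/C(C)=C/C(=O)OCC | intermediate
7 | ethyl (2E,5R)-6-hydroxy-3,5-dimethylhex-2-enoate | OC[C@H](C)C/C(C)=C/C(=O)OCC | intermediate
8 | ethyl (2E,5R)-3,5-dimethyl-6-oxohex-2-enoate | O=C[C@H](C)C/C(C)=C/C(=O)OCC | intermediate
9 | diisopinocampheylborinate of 10 | C=C[C@H](C)[C@H](OB([C@@H]1C[C@@H]2C[C@H]([C@H]1C)C2(C)C)[C@@H]1C[C@@H]2C[C@H]([C@H]1C)C2(C)C)[C@H](C)C/C(C)=C/C(=O)OCC | intermediate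
10 | ethyl (2E,5R,6R,7S)-6-hydroxy-3,5,7-trimethylnona-2,8-dienoate | C=C[C@H](C)[C@H](O)[C@H](C)C/C(C)=C/C(=O)OCC | intermediate
11 | ethyl (2E,5R,6R,7S)-6-[(tert-butyldimethylsilyl)oxy]-3,5,7-trimethylnona-2,8-dienoate | C=C[C@H](C)[C@H](O[Si](C)(C)C(C)(C)C)[C@H](C)C/C(C)=C/C(=O)OCC | intermediate
12 | ethyl (2E,5R,6R,7S)-6-[(tert-butyldimethylsilyl)oxy]-8,9-dihydroxy-3,5,7-trimethylnon-2-enoate (C8 epimers) | OCC(O)[C@H](C)[C@H](O[Si](C)(C)C(C)(C)C)[C@H](C)C/C(C)=C/C(=O)OCC | intermediate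
13 | ethyl (2E,5R,6R,7R)-6-[(tert-butyldimethylsilyl)oxy]-3,5,7-trimethyl-8-oxooct-2-enoate | O=C[C@H](C)[C@H](O[Si](C)(C)C(C)(C)C)[C@H](C)C/C(C)=C/C(=O)OCC | intermediate
14 | methyl 2-hydroxyacetate | COC(=O)CO | starting material
15 | methyl 2-[(tert-butyldimethylsilyl)oxy]acetate | COC(=O)CO[Si](C)(C)C(C)(C)C | intermediate
16 | 2-[(tert-butyldimethylsilyl)oxy]-N-methoxy-N-methylacetamide | CON(C)C(=O)CO[Si](C)(C)C(C)(C)C | intermediate
17 | 1-[(tert-butyldimethylsilyl)oxy]pent-3-yn-2-one | CC#CC(=O)CO[Si](C)(C)C(C)(C)C | intermediate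
18 | (2R)-1-[(tert-butyldimethylsilyl)oxy]pent-3-yn-2-ol | CC#C[C@@H](O)CO[Si](C)(C)C(C)(C)C | intermediate
19 | (2R)-1-[(tert-butyldimethylsilyl)oxy]pent-3-yn-2-yl methanesulfonate | CC#C[C@@H](OS(C)(=O)=O)CO[Si](C)(C)C(C)(C)C | intermediate
20 | ethyl{(aR)-5-[(tert-butyldimethylsilyl)oxy]penta-2,3-dien-2-yl}zinc | CC[Zn]C(C)=[C@]=C([H])CO[Si](C)(C)C(C)(C)C | intermediate
21 | ethyl (2E,5R,6R,7S,8R,9S)-6-[(tert-butyldimethylsilyl)oxy]-9-{[(tert-butyldimethylsilyl)oxy]methyl}-8-hydroxy-3,5,7-trimethyldodec-2-en-10-ynoate | CC#C[C@@H](CO[Si](C)(C)C(C)(C)C)[C@@H](O)[C@H](C)[C@H](O[Si](C)(C)C(C)(C)C)[C@H](C)C/C(C)=C/C(=O)OCC | intermediate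
22 | ethyl (2E,5R,6R,7S,8R,9S,10E)-6-[(tert-butyldimethylsilyl)oxy]-9-{[(tert-butyldimethylsilyl)oxy]methyl}-8-hydroxy-3,5,7-trimethyl-11-(tributylstannyl)dodeca-2,10-dienoate | CCCC[Sn](CCCC)(CCCC)/C(C)=C/[C@@H](CO[Si](C)(C)C(C)(C)C)[C@@H](O)[C@H](C)[C@H](O[Si](C)(C)C(C)(C)C)[C@H](C)C/C(C)=C/C(=O)OCC | intermediate
23 | ethyl (2E,5R,6R,7S,8R,9S,10E)-6-[(tert-butyldimethylsilyl)oxy]-9-{[(tert-butyldimethylsilyl)oxy]methyl}-8-hydroxy-11-iodo-3,5,7-trimethyldodeca-2,10-dienoate | I/C(C)=C/[C@@H](CO[Si](C)(C)C(C)(C)C)[C@@H](O)[C@H](C)[C@H](O[Si](C)(C)C(C)(C)C)[C@H](C)C/C(C)=C/C(=O)OCC | intermediate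
24 | (2E,5R,6R,7S,8R,9S,10E)-6-[(tert-butyldimethylsilyl)oxy]-9-{[(tert-butyldimethylsilyl)oxy]methyl}-8-hydroxy-11-iodo-3,5,7-trimethyldodeca-2,10-dienoic acid | I/C(C)=C/[C@@H](CO[Si](C)(C)C(C)(C)C)[C@@H](O)[C@H](C)[C@H](O[Si](C)(C)C(C)(C)C)[C@H](C)C/C(C)=C/C(=O)O | intermediate
25 | tert-butyldimethyl{[(2R)-2-methylpent-4-yn-1-yl]oxy}silane | CC(C)(C)[Si](C)(C)OC[C@H](C)CC#C | intermediate
26 | (2R)-2-methylpent-4-yn-1-ol | OC[C@H](C)CC#C | intermediate
27 | (2R)-2-methylpent-4-ynal | O=C[C@H](C)CC#C | intermediate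
28 | (4R,5Z)-6-iodo-4-methyloct-5-en-1-yne | CCC(=C/[C@H](C)CC#C)/I | intermediate
29 | prop-2-yn-1-ol | C#CCO | starting material
30 | (2E)-3-(tributylstannyl)prop-2-en-1-ol | CCCC[Sn](CCCC)(CCCC)/C=C/CO | intermediate
31 | (2E)-3-(tributylstannyl)prop-2-enal | CCCC[Sn](CCCC)(CCCC)/C=C/C=O | intermediate
32 | diisopinocampheylborinate of 33 | CCCC[Sn](CCCC)(CCCC)/C=C/[C@@H](OB([C@@H]1C[C@@H]2C[C@H]([C@H]1C)C2(C)C)[C@@H]1C[C@@H]2C[C@H]([C@H]1C)C2(C)C)[C@@H](C)C=C | intermediate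
33 | (1E,3S,4S)-4-methyl-1-(tributylstannyl)hexa-1,5-dien-3-ol | CCCC[Sn](CCCC)(CCCC)/C=C/[C@@H](O)[C@@H](C)C=C | intermediate
34 | (1E,3S,4S)-4-methyl-1-(tributylstannyl)hexa-1,5-dien-3-yl prop-2-enoate | CCCC[Sn](CCCC)(CCCC)/C=C/[C@@H](OC(=O)C=C)[C@@H](C)C=C | intermediate
35 | (5S,6S)-5-methyl-6-[(E)-2-(tributylstannyl)ethenyl]-5,6-dihydro-2H-pyran-2-one | CCCC[Sn](CCCC)(CCCC)/C=C/[C@H]1OC(=O)C=C[C@@H]1C | intermediate
36 | (5S,6R)-6-[(1E,3Z,5R)-3-ethyl-5-methylocta-1,3-dien-7-yn-1-yl]-5-methyl-5,6-dihydro-2H-pyran-2-one | CCC(=C/[C@H](C)CC#C)/C=C/[C@H]1OC(=O)C=C[C@@H]1C | intermediate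
37 | (5S,6R)-6-[(1E,3Z,5R,7E)-3-ethyl-5-methyl-8-(tributylstannyl)octa-1,3,7-trien-1-yl]-5-methyl-5,6-dihydro-2H-pyran-2-one | CCC(=C/[C@H](C)C/C=C/[Sn](CCCC)(CCCC)CCCC)/C=C/[C@H]1OC(=O)C=C[C@@H]1C | intermediate
38 | (2E,5R,6R,7S,8R,9S,10E,12E,15R,16Z,18E)-6-[(tert-butyldimethylsilyl)oxy]-9-{[(tert-butyldimethylsilyl)oxy]methyl}-17-ethyl-8-hydroxy-3,5,7,11,15-pentamethyl-19-[(2R,3S)-3-methyl-6-oxo-3,6-dihydro-2H-pyran-2-yl]nonadeca-2,10,12,16,18-pentaenoic acid | CCC(=C/[C@H](C)C/C=C/C(C)=C/[C@@H](CO[Si](C)(C)C(C)(C)C)[C@@H](O)[C@H](C)[C@H](O[Si](C)(C)C(C)(C)C)[C@H](C)C/C(C)=C/C(=O)O)/C=C/[C@H]1OC(=O)C=C[C@@H]1C | intermediate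
39 | (2E,5R,6R,7R,9S,10E,12E,15R,16Z,18E)-6-[(tert-butyldimethylsilyl)oxy]-9-{[(tert-butyldimethylsilyl)oxy]methyl}-17-ethyl-3,5,7,11,15-pentamethyl-19-[(2R,3S)-3-methyl-6-oxo-3,6-dihydro-2H-pyran-2-yl]-8-oxononadeca-2,10,12,16,18-pentaenoic acid | CCC(=C/[C@H](C)C/C=C/C(C)=C/[C@@H](CO[Si](C)(C)C(C)(C)C)C(=O)[C@H](C)[C@H](O[Si](C)(C)C(C)(C)C)[C@H](C)C/C(C)=C/C(=O)O)/C=C/[C@H]1OC(=O)C=C[C@@H]1C | intermediate
40 | (2E,5R,6R,7R,9S,10E,12E,15R,16Z,18E)-17-ethyl-6-hydroxy-9-(hydroxymethyl)-3,5,7,11,15-pentamethyl-19-[(2R,3S)-3-methyl-6-oxo-3,6-dihydro-2H-pyran-2-yl]-8-oxononadeca-2,10,12,16,18-pentaenoic acid | CCC(=C/[C@H](C)C/C=C/C(C)=C/[C@@H](CO)C(=O)[C@H](C)[C@H](O)[C@H](C)C/C(C)=C/C(=O)O)/C=C/[C@H]1OC(=O)C=C[C@@H]1C | target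

**Count**

Total steps: 29. Longest linear sequence: 13 steps (steps 1–7, 13–15, 27–29); the other branches reach the target in 11 (steps 8–15, 27–29) and 10 steps (steps 1, 16–19, 25–29 and steps 20–29).

**Three steps most likely to fail, with fallbacks**

Step 13. The allenylzinc carries a β-silyloxy group in its propargylic form, so it may eliminate or add with poor selectivity. The fallback sets out from 13 and comes back at 23; it forms C8–C9 by an auxiliary-controlled aldol instead. Pent-3-yn-1-ol is hydrozirconated with Cp2Zr(H)Cl and iodinated to (3E)-4-iodopent-3-en-1-ol F1. Oxidation with CrO3/H2SO4 in acetone gives (3E)-4-iodopent-3-enoic acid F2. Pivaloyl chloride/Et3N followed by lithiated (R)-4-benzyl-1,3-oxazolidin-2-one gives (4R)-4-benzyl-3-[(3E)-4-iodopent-3-enoyl]-1,3-oxazolidin-2-one F3. Its dibutylboron dienolate (Bu2BOTf, i-Pr2NEt, CH2Cl2, −78 °C) reacts through the α-carbon with 13 to give the Evans syn aldol ethyl (2E,5R,6R,7S,8S,9R,10E)-9-{[(4R)-4-benzyl-2-oxo-1,3-oxazolidin-3-yl]carbonyl}-6-[(tert-butyldimethylsilyl)oxy]-8-hydroxy-11-iodo-3,5,7-trimethyldodeca-2,10-dienoate F4. LiBH4/MeOH in Et2O at 0 °C removes the auxiliary to give ethyl (2E,5R,6R,7S,8R,9S,10E)-6-[(tert-butyldimethylsilyl)oxy]-8-hydroxy-9-(hydroxymethyl)-11-iodo-3,5,7-trimethyldodeca-2,10-dienoate F5. TBSCl/imidazole silylates only the primary hydroxyl and gives 23.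

Step 19. The iodo-ylide olefination is low-yielding, may give Z/E mixtures, and uses a volatile, epimerisable aldehyde. The fallback sets out from 27 and comes back at 36; it builds the trisubstituted alkene by two successive cross-couplings on a dibromoalkene. CBr4/PPh3 converts 27 into (4R)-6,6-dibromo-4-methylhex-5-en-1-yne F6. Trans-selective Negishi mono-ethylation (EtZnCl, PdCl2(DPEphos), THF) replaces the bromine trans to the chain and gives (4R,5Z)-6-bromo-4-methyloct-5-en-1-yne F7. Stille coupling of F7 with 35 (Pd(t-Bu3P)2, NMP, 50 °C) with retention gives 36.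

Step 26. Palladium with tin hydride can also reduce or open the allylic lactone. The fallback sets out from 36 and comes back at 38; it replaces tin by boron and the Stille by a Suzuki union. Hydroboration of 36 with pinacolborane (Cp2Zr(H)Cl 10 mol %, Et3N, CH2Cl2, rt) gives (5S,6R)-6-[(1E,3Z,5R,7E)-3-ethyl-5-methyl-8-(4,4,5,5-tetramethyl-1,3,2-dioxaborolan-2-yl)octa-1,3,7-trien-1-yl]-5-methyl-5,6-dihydro-2H-pyran-2-one F8. Suzuki–Miyaura coupling of F8 with 24 (Pd(PPh3)4, TlOEt, THF/H2O 3:1, rt, short contact) gives 38.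

**Further compounds**

F1 | step 13 | (3E)-4-iodopent-3-en-1-ol | I/C(C)=C/CCO
F2 | step 13 | (3E)-4-iodopent-3-enoic acid | I/C(C)=C/CC(=O)O
F3 | step 13 | (4R)-4-benzyl-3-[(3E)-4-iodopent-3-enoyl]-1,3-oxazolidin-2-one | I/C(C)=C/CC(=O)N1C(=O)OC[C@H]1Cc1ccccc1
F4 | step 13 | ethyl (2E,5R,6R,7S,8S,9R,10E)-9-{[(4R)-4-benzyl-2-oxo-1,3-oxazolidin-3-yl]carbonyl}-6-[(tert-butyldimethylsilyl)oxy]-8-hydroxy-11-iodo-3,5,7-trimethyldodeca-2,10-dienoate | I/C(C)=C/[C@H]([C@@H](O)[C@H](C)[C@H](O[Si](C)(C)C(C)(C)C)[C@H](C)C/C(C)=C/C(=O)OCC)C(=O)N1C(=O)OC[C@H]1Cc1ccccc1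
F5 | step 13 | ethyl (2E,5R,6R,7S,8R,9S,10E)-6-[(tert-butyldimethylsilyl)oxy]-8-hydroxy-9-(hydroxymethyl)-11-iodo-3,5,7-trimethyldodeca-2,10-dienoate | I/C(C)=C/[C@@H](CO)[C@@H](O)[C@H](C)[C@H](O[Si](C)(C)C(C)(C)C)[C@H](C)C/C(C)=C/C(=O)OCC
F6 | step 19 | (4R)-6,6-dibromo-4-methylhex-5-en-1-yne | BrC(Br)=C[C@H](C)CC#C
F7 | step 19 | (4R,5Z)-6-bromo-4-methyloct-5-en-1-yne | CCC(=C/[C@H](C)CC#C)/Br
F8 | step 26 | (5S,6R)-6-[(1E,3Z,5R,7E)-3-ethyl-5-methyl-8-(4,4,5,5-tetramethyl-1,3,2-dioxaborolan-2-yl)octa-1,3,7-trien-1-yl]-5-methyl-5,6-dihydro-2H-pyran-2-one | CCC(=C/[C@H](C)C/C=C/B1OC(C)(C)C(C)(C)O1)/C=C/[C@H]1OC(=O)C=C[C@@H]1C
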